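The C7 acetoxy carbon and the C8 peroxy carbon of the 1,2-dioxane (cembrane numbering) are read as a former (7Z)-olefin, so the C6–C7 bond becomes an sp3–sp2 bond. One operation, chemoselective 9-BBN hydroboration of a terminal 1,3-diene followed by intramolecular B-alkyl Suzuki–Miyaura coupling with a (Z)-alkenyl iodide, turns the dienyl end into the C5 and C6 methylenes and closes the 14-membered carbocycle with three defined olefins. The precursor is an open-chain cis-α-methylene-γ-butyrolactone carrying the dienyl arm at C2 and an iodoalkenyl chain at C1. Epoxidation of the new olefin, perhydrolysis at C8 and peroxide alkylation at C11 then build the dioxane.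

Key step: step 16

Remark: cembrane numbering is used for ring compounds: C1–C14 form the carbocycle, C1 carries C15 (which bears the C17 methylene and the C16 carbonyl), the lactone oxygen sits on C2, and C18, C19 and C20 are the methyl groups on C4, C8 and C12.
Remark: compounds 1, 5, 8, 9 and 19 are taken as commercially available.

Step 1
Reactants: 1 prop-2-yn-1-ol
Product: 3 (2Z)-3-iodo-2-methylprop-2-en-1-ol, via vinylmagnesium alkoxide 2 (not isolated)
Conditions: MeMgBr (2.5 equiv), CuI (10 mol %), THF, −20 °C to rt; then I2, Et2O, −78 to 0 °C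
Reagents that add atoms: methylmagnesium bromide C[Mg]Br; iodine II
Why: copper-catalysed anti-carbomagnesiation of the propargylic alkoxide should place methyl on the internal carbon and magnesium cis to the CH2O group in a five-membered chelate, and iodinolysis with retention gives the (Z)-iodoalkene that becomes C7=C8.

Step 2
Reactants: 3 (2Z)-3-iodo-2-methylprop-2-en-1-ol
Product: 4 (1Z)-3-bromo-1-iodo-2-methylprop-1-ene
Conditions: CBr4, PPh3, CH2Cl2, 0 °C
Reagents that add atoms: carbon tetrabromide BrC(Br)(Br)Br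
Why: Appel bromination should convert the primary allylic alcohol into the bromide without allylic transposition or loss of the (Z)-iodoalkene geometry.

Step 3
Reactants: 5 (2E)-3-methylpent-2-en-4-yn-1-ol
Product: 6 (2E)-3-methylpenta-2,4-dien-1-ol
Conditions: H2 (1 atm), Pd/CaCO3 poisoned with Pb(OAc)2 (Lindlar catalyst), quinoline, EtOAc, rt
Reagents that add atoms: none
Why: Lindlar semi-hydrogenation of the terminal alkyne should stop at the vinyl group and leave the (E)-trisubstituted olefin untouched.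

Step 4
Reactants: 6 (2E)-3-methylpenta-2,4-dien-1-ol
Product: 7 (2E)-3-methylpenta-2,4-dienal
Conditions: MnO2, CH2Cl2, rt
Reagents that add atoms: none
Why: allylic oxidation with MnO2 should give the dienal (used as a solution) without isomerizing the (E)-olefin that becomes C3=C4.

Step 5
Reactants: 8 3-[(tert-butyldimethylsilyl)oxy]propanal; 9 ethyl 2-[bis(2,2,2-trifluoroethoxy)phosphoryl]propanoate
Product: 10 ethyl (2Z)-5-[(tert-butyldimethylsilyl)oxy]-2-methylpent-2-enoate
Conditions: KN(SiMe3)2, 18-crown-6, THF, −78 °C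
Reagents that add atoms: none
Why: Still–Gennari olefination with the electron-poor phosphonate under dissociating conditions should give the kinetic (Z)-enoate, which fixes the future 12Z olefin with C11 and C14 cis.

Step 6
Reactants: 10 ethyl (2Z)-5-[(tert-butyldimethylsilyl)oxy]-2-methylpent-2-enoate
Product: 11 (2Z)-5-[(tert-butyldimethylsilyl)oxy]-N-methoxy-N,2-dimethylpent-2-enamide
Conditions: MeNH(OMe)·HCl, i-PrMgCl, THF, −20 to 0 °C
Reagents that add atoms: N,O-dimethylhydroxylamine hydrochloride CNOC.Cl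
Why: aminolysis of the ester by the magnesium amide (Weinreb amide formation) should leave the (Z)-olefin and the silyl ether intact.

Step 7
Reactants: 11 (2Z)-5-[(tert-butyldimethylsilyl)oxy]-N-methoxy-N,2-dimethylpent-2-enamide
Product: 12 (3Z)-6-[(tert-butyldimethylsilyl)oxy]-3-methylhex-3-en-2-one
Conditions: MeMgBr, THF, −78 to 0 °C
Reagents that add atoms: methylmagnesium bromide C[Mg]Br
Why: Weinreb ketone synthesis, in which the chelated tetrahedral intermediate prevents over-addition, should give the (Z)-methyl enone whose methyl group becomes C10.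

Step 8
Reactants: 12 (3Z)-6-[(tert-butyldimethylsilyl)oxy]-3-methylhex-3-en-2-one; 4 (1Z)-3-bromo-1-iodo-2-methylprop-1-ene
Product: 14 (1Z,6Z)-9-[(tert-butyldimethylsilyl)oxy]-1-iodo-2,6-dimethylnona-1,6-dien-5-one, via lithium enolate 13 (not isolated)
Conditions: LiN(i-Pr)2, THF, −78 °C; then 4, DMPU, −78 to −30 °C
Reagents that add atoms: none
Why: kinetic deprotonation at the α′-methyl group gives the cross-conjugated enolate, which should be C-alkylated by the reactive allylic bromide (SN2) to form the C9–C10 bond without touching either (Z)-olefin.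

Step 9
Reactants: 14 (1Z,6Z)-9-[(tert-butyldimethylsilyl)oxy]-1-iodo-2,6-dimethylnona-1,6-dien-5-one
Product: 15 (1Z,5S,6Z)-9-[(tert-butyldimethylsilyl)oxy]-1-iodo-2,6-dimethylnona-1,6-dien-5-ol
Conditions: (R)-2-methyl-CBS-oxazaborolidine (20 mol %), catecholborane, toluene, −78 °C
Reagents that add atoms: none
Why: in this Corey–Bakshi–Shibata reduction the α-methylalkenyl group acts as the large substituent, so the (R)-oxazaborolidine should deliver hydride to give the (S)-carbinol that becomes C11, and catecholborane at −78 °C leaves the iodoalkene alone.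

Step 10
Reactants: 15 (1Z,5S,6Z)-9-[(tert-butyldimethylsilyl)oxy]-1-iodo-2,6-dimethylnona-1,6-dien-5-ol
Product: 16 (1Z,5S,6Z)-5,9-bis[(tert-butyldimethylsilyl)oxy]-1-iodo-2,6-dimethylnona-1,6-diene
Conditions: TBSOTf, 2,6-lutidine, CH2Cl2, −78 to 0 °C
Reagents that add atoms: tert-butyldimethylsilyl trifluoromethanesulfonate CC(C)(C)[Si](C)(C)OS(=O)(=O)C(F)(F)F
Why: silylation of the hindered secondary allylic alcohol should protect the C11 oxygen through the oxidation, allylation and coupling steps.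

Step 11
Reactants: 16 (1Z,5S,6Z)-5,9-bis[(tert-butyldimethylsilyl)oxy]-1-iodo-2,6-dimethylnona-1,6-diene
Product: 17 (3Z,5S,8Z)-5-[(tert-butyldimethylsilyl)oxy]-9-iodo-4,8-dimethylnona-3,8-dien-1-ol
Conditions: HF·pyridine, pyridine, THF, 0 °C
Reagents that add atoms: none
Why: under buffered HF·pyridine the primary silyl ether should be cleaved much faster than the hindered secondary allylic one.

Step 12
Reactants: 17 (3Z,5S,8Z)-5-[(tert-butyldimethylsilyl)oxy]-9-iodo-4,8-dimethylnona-3,8-dien-1-ol
Product: 18 (3Z,5S,8Z)-5-[(tert-butyldimethylsilyl)oxy]-9-iodo-4,8-dimethylnona-3,8-dienal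
Conditions: Dess–Martin periodinane, NaHCO3, CH2Cl2, 0 °C
Reagents that add atoms: none
Why: buffered Dess–Martin oxidation should give the β,γ-unsaturated aldehyde without moving the (Z)-olefin into conjugation, and the aldehyde is used crude at once.

Step 13
Reactants: 18 (3Z,5S,8Z)-5-[(tert-butyldimethylsilyl)oxy]-9-iodo-4,8-dimethylnona-3,8-dienal; 19 methyl prop-2-ynoate
Product: 21 methyl (5Z,7S,10Z)-7-[(tert-butyldimethylsilyl)oxy]-3-hydroxy-11-iodo-6,10-dimethyl-2-methylideneundeca-5,10-dienoate (mixture of C3 epimers), via alkenylalane 20 (not isolated)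
Conditions: 19, i-Bu2AlH, HMPA, THF, 0 °C; then 18, 0 °C to rt
Reagents that add atoms: none
Why: hydroalumination of the propiolate gives the α-aluminoacrylate, which should add to the aldehyde to give the Morita–Baylis–Hillman-type adduct without amine base, so the skipped enal is not isomerized; the new carbinol centre is erased in step 14.

Step 14
Reactants: 21 methyl (5Z,7S,10Z)-7-[(tert-butyldimethylsilyl)oxy]-3-hydroxy-11-iodo-6,10-dimethyl-2-methylideneundeca-5,10-dienoate
Product: 22 methyl (2Z,5Z,7S,10Z)-2-(bromomethyl)-7-[(tert-butyldimethylsilyl)oxy]-11-iodo-6,10-dimethylundeca-2,5,10-trienoate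
Conditions: NBS, Me2S, CH2Cl2, 0 °C to rt
Reagents that add atoms: N-bromosuccinimide O=C1CCC(=O)N1Br
Why: SN2′ displacement of the sulfonium-activated hydroxyl by bromide should transpose the allylic system and give the thermodynamically preferred (2Z)-2-(bromomethyl)enoate, in which the chain is cis to CH2Br.

Step 15
Reactants: 22 methyl (2Z,5Z,7S,10Z)-2-(bromomethyl)-7-[(tert-butyldimethylsilyl)oxy]-11-iodo-6,10-dimethylundeca-2,5,10-trienoate; 7 (2E)-3-methylpenta-2,4-dienal
Product: 24 (4S,5S)-4-[(2Z,4S,7Z)-4-[(tert-butyldimethylsilyl)oxy]-8-iodo-3,7-dimethylocta-2,7-dien-1-yl]-3-methylidene-5-[(1E)-2-methylbuta-1,3-dien-1-yl]oxolan-2-one, via hydroxy ester 23 (not isolated)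
Conditions: CrCl2 (10 mol %), chiral carbazole-bis(oxazoline) ligand (12 mol %, enantiomer chosen for Re-face addition), Mn, Me3SiCl, THF, rt; then aq. citric acid; PPTS, CH2Cl2, rt
Reagents that add atoms: none
Why: in this catalytic asymmetric Nozaki–Hiyama–Kishi-type 2-(alkoxycarbonyl)allylation the γ-substituted allylchromium keeps its chain cis to the CH2Cr carbon and adds at C1 through a closed chair, which should give the syn adduct, the ligand directs attack on the Re face of the aldehyde to set C2 (S) and so C1 (S), and the hydroxy ester closes to the cis lactone on acid work-up; without a nickel cocatalyst the alkenyl iodide is inert toward divalent chromium.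

Step 16
Reactants: 24 (4S,5S)-4-[(2Z,4S,7Z)-4-[(tert-butyldimethylsilyl)oxy]-8-iodo-3,7-dimethylocta-2,7-dien-1-yl]-3-methylidene-5-[(1E)-2-methylbuta-1,3-dien-1-yl]oxolan-2-one
Product: 26 (1S,2S,3E,7Z,11S,12Z)-11-[(tert-butyldimethylsilyl)oxy]cembra-3,7,12,15(17)-tetraen-16,2-olide, via B-alkylborane 25 (not isolated)
Conditions: 9-BBN (1.1 equiv), THF, 0 °C to rt; then slow addition to Pd(dppf)Cl2 (20 mol %), AsPh3, Cs2CO3, DMF/THF/H2O, rt, final concentration about 1 mM
Reagents that add atoms: none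
Why: 9-BBN adds anti-Markovnikov to the monosubstituted C5=C6 terminus of the diene to give the primary C6 borane 25, after which oxidative addition of zerovalent palladium into the C7–I bond, base-assisted transmetalation of the C6 alkyl group and reductive elimination form the C6–C7 bond. The closest known reaction type is the B-alkyl Suzuki–Miyaura macrocyclization of an ω-alkenyl alkenyl iodide after in situ hydroboration. The 14-membered carbocycle closes by intramolecular cross-coupling at the alkenyl carbon under high dilution, and no other ring is formed. No stereocentre is created: the (7Z) geometry should be transferred with retention from the alkenyl iodide, and the (3E) and (12Z) olefins and the C1, C2 and C11 centres are not touched. The step needs hydroboration at the diene terminus only, which should follow because it is the sole monosubstituted olefin while the α-methylene lactone is 1,1-disubstituted and electron-poor and the other olefins are trisubstituted, and it needs cyclization over oligomerization, which slow addition of the borane to the catalyst secures.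

Step 17
Reactants: 26 (1S,2S,3E,7Z,11S,12Z)-11-[(tert-butyldimethylsilyl)oxy]cembra-3,7,12,15(17)-tetraen-16,2-olide
Product: 27 (1S,2S,3E,7Z,11S,12Z)-11-hydroxycembra-3,7,12,15(17)-tetraen-16,2-olide
Conditions: Bu4NF, AcOH, THF, 0 °C to rt
Reagents that add atoms: none
Why: fluoride should cleave the secondary silyl ether, and buffering with acetic acid keeps alkoxide and fluoride from attacking the α-methylene lactone.

Step 18
Reactants: 27 (1S,2S,3E,7Z,11S,12Z)-11-hydroxycembra-3,7,12,15(17)-tetraen-16,2-olide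
Product: 29 (1S,2S,3E,7Z,11R,12Z)-11-chlorocembra-3,7,12,15(17)-tetraen-16,2-olide, via allylic mesylate 28 (not isolated)
Conditions: MsCl, 2,4,6-collidine, LiCl, DMF, 0 °C
Reagents that add atoms: lithium chloride [Li+].[Cl-]
Why: the alcohol is mesylated and the allylic mesylate should be displaced in situ by chloride in an SN2 reaction with inversion, giving the (11R)-chloride that allows a second inversion in step 21.

Step 19
Reactants: 29 (1S,2S,3E,7Z,11R,12Z)-11-chlorocembra-3,7,12,15(17)-tetraen-16,2-olide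
Product: 30 (1S,2S,3E,7S,8R,11R,12Z)-11-chloro-7,8-epoxycembra-3,12,15(17)-trien-16,2-olide
Conditions: L-fructose-derived Shi ketone (30 mol %), Oxone (2KHSO5·KHSO4·K2SO4), K2CO3, Bu4NHSO4, Na2B4O7 buffer, MeCN/dimethoxymethane/H2O, 0 °C
Reagents that add atoms: Oxone (potassium peroxymonosulfate) [K+].[O-]S(=O)(=O)OO
Why: in this Shi epoxidation the chiral dioxirane should attack only C7=C8, the one electron-rich olefin not deactivated by an allylic oxygen, an allylic chlorine or a carbonyl group, and the spiro transition state of the L-fructose-derived ketone should give the (7S,8R)-epoxide.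

Step 20
Reactants: 30 (1S,2S,3E,7S,8R,11R,12Z)-11-chloro-7,8-epoxycembra-3,12,15(17)-trien-16,2-olide
Product: 31 (1S,2S,3E,7S,8S,11R,12Z)-11-chloro-8-hydroperoxy-7-hydroxycembra-3,12,15(17)-trien-16,2-olide
Conditions: H2O2 (anhydrous, in Et2O), H3PMo12O40 (5 mol %), Et2O, rt
Reagents that add atoms: hydrogen peroxide OO
Why: in this molybdenum-catalysed perhydrolysis hydrogen peroxide should open the activated trisubstituted epoxide at the tertiary carbon C8 with inversion, which sets C8 (S) and frees the C7 (S) alcohol.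

Step 21
Reactants: 31 (1S,2S,3E,7S,8S,11R,12Z)-11-chloro-8-hydroperoxy-7-hydroxycembra-3,12,15(17)-trien-16,2-olide
Product: 32 (1S,2S,3E,7S,8S,11S,12Z)-8,11-epidioxy-7-hydroxycembra-3,12,15(17)-trien-16,2-olide
Conditions: Cs2CO3, DMF, 0 °C
Reagents that add atoms: none
Why: the caesium peroxide anion should displace the allylic chloride at C11 in a 6-exo-tet SN2 alkylation with inversion, closing the 1,2-dioxane with C11 (S), and the more acidic hydroperoxide reacts in preference to the C7 alcohol.

Step 22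
Reactants: 32 (1S,2S,3E,7S,8S,11S,12Z)-8,11-epidioxy-7-hydroxycembra-3,12,15(17)-trien-16,2-olide
Product: 33 (1S,2S,3E,7S,8S,11S,12Z)-7-acetoxy-8,11-epidioxycembra-3,12,15(17)-trien-16,2-olide (CNP0238885.1)
Conditions: Ac2O, pyridine, DMAP (cat.), CH2Cl2, 0 °C
Reagents that add atoms: acetic anhydride CC(=O)OC(C)=O
Why: acylation of the secondary C7 alcohol at 0 °C should be tolerated by the dialkyl peroxide and the α-methylene lactone.

Compound list
1 | prop-2-yn-1-ol | C#CCO | starting material
2 | bromomagnesium (2Z)-3-(bromomagnesio)-2-methylprop-2-en-1-olate | Br[Mg]OC/C(C)=C\[Mg]Br | intermediate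
3 | (2Z)-3-iodo-2-methylprop-2-en-1-ol | OC/C(C)=C\I | intermediate
4 | (1Z)-3-bromo-1-iodo-2-methylprop-1-ene | BrC/C(C)=C\I | intermediate
5 | (2E)-3-methylpent-2-en-4-yn-1-ol | OC/C=C(\C)C#C | starting material
6 | (2E)-3-methylpenta-2,4-dien-1-ol | OC/C=C(\C)C=C | intermediate
7 | (2E)-3-methylpenta-2,4-dienal | O=C/C=C(\C)C=C | intermediate
8 | 3-[(tert-butyldimethylsilyl)oxy]propanal | O=CCCO[Si](C)(C)C(C)(C)C | starting material
9 | ethyl 2-[bis(2,2,2-trifluoroethoxy)phosphoryl]propanoate | CCOC(=O)C(C)P(=O)(OCC(F)(F)F)OCC(F)(F)F | starting material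
10 | ethyl (2Z)-5-[(tert-butyldimethylsilyl)oxy]-2-methylpent-2-enoate | CCOC(=O)/C(C)=C\CCO[Si](C)(C)C(C)(C)C | intermediate
11 | (2Z)-5-[(tert-butyldimethylsilyl)oxy]-N-methoxy-N,2-dimethylpent-2-enamide | CON(C)C(=O)/C(C)=C\CCO[Si](C)(C)C(C)(C)C | intermediate
12 | (3Z)-6-[(tert-butyldimethylsilyl)oxy]-3-methylhex-3-en-2-one | CC(=O)/C(C)=C\CCO[Si](C)(C)C(C)(C)C | intermediate
13 | lithium (3Z)-6-[(tert-butyldimethylsilyl)oxy]-3-methylhexa-1,3-dien-2-olate | [Li]OC(=C)/C(C)=C\CCO[Si](C)(C)C(C)(C)C | intermediate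
14 | (1Z,6Z)-9-[(tert-butyldimethylsilyl)oxy]-1-iodo-2,6-dimethylnona-1,6-dien-5-one | I/C=C(C)\CCC(=O)/C(C)=C\CCO[Si](C)(C)C(C)(C)C | intermediate
15 | (1Z,5S,6Z)-9-[(tert-butyldimethylsilyl)oxy]-1-iodo-2,6-dimethylnona-1,6-dien-5-ol | I/C=C(C)\CC[C@H](O)/C(C)=C\CCO[Si](C)(C)C(C)(C)C | intermediate
16 | (1Z,5S,6Z)-5,9-bis[(tert-butyldimethylsilyl)oxy]-1-iodo-2,6-dimethylnona-1,6-diene | I/C=C(C)\CC[C@H](O[Si](C)(C)C(C)(C)C)/C(C)=C\CCO[Si](C)(C)C(C)(C)C | intermediate
17 | (3Z,5S,8Z)-5-[(tert-butyldimethylsilyl)oxy]-9-iodo-4,8-dimethylnona-3,8-dien-1-ol | I/C=C(C)\CC[C@H](O[Si](C)(C)C(C)(C)C)/C(C)=C\CCO | intermediate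
18 | (3Z,5S,8Z)-5-[(tert-butyldimethylsilyl)oxy]-9-iodo-4,8-dimethylnona-3,8-dienal | I/C=C(C)\CC[C@H](O[Si](C)(C)C(C)(C)C)/C(C)=C\CC=O | intermediate
19 | methyl prop-2-ynoate | C#CC(=O)OC | starting material
20 | methyl 2-(diisobutylalumanyl)prop-2-enoate | C=C(C(=O)OC)[Al](CC(C)C)CC(C)C | intermediate
21 | methyl (5Z,7S,10Z)-7-[(tert-butyldimethylsilyl)oxy]-3-hydroxy-11-iodo-6,10-dimethyl-2-methylideneundeca-5,10-dienoate (C3 epimers) | I/C=C(C)\CC[C@H](O[Si](C)(C)C(C)(C)C)/C(C)=C\CC(O)C(=C)C(=O)OC | intermediate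
22 | methyl (2Z,5Z,7S,10Z)-2-(bromomethyl)-7-[(tert-butyldimethylsilyl)oxy]-11-iodo-6,10-dimethylundeca-2,5,10-trienoate | I/C=C(C)\CC[C@H](O[Si](C)(C)C(C)(C)C)/C(C)=C\C/C=C(\CBr)C(=O)OC | intermediate
23 | methyl (3S,5Z,7S,10Z)-7-[(tert-butyldimethylsilyl)oxy]-3-[(1S,2E)-1-hydroxy-3-methylpenta-2,4-dien-1-yl]-11-iodo-6,10-dimethyl-2-methylideneundeca-5,10-dienoate | I/C=C(C)\CC[C@H](O[Si](C)(C)C(C)(C)C)/C(C)=C\C[C@@H](C(=C)C(=O)OC)[C@@H](O)/C=C(\C)C=C | intermediate
24 | (4S,5S)-4-[(2Z,4S,7Z)-4-[(tert-butyldimethylsilyl)oxy]-8-iodo-3,7-dimethylocta-2,7-dien-1-yl]-3-methylidene-5-[(1E)-2-methylbuta-1,3-dien-1-yl]oxolan-2-one | I/C=C(C)\CC[C@H](O[Si](C)(C)C(C)(C)C)/C(C)=C\C[C@@H]1[C@H](/C=C(\C)C=C)OC(=O)C1=C | intermediate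
25 | B-alkyl-9-BBN adduct of 24 (9-borabicyclo[3.3.1]nonan-9-yl on C6, the former diene terminus) | I/C=C(C)\CC[C@H](O[Si](C)(C)C(C)(C)C)/C(C)=C\C[C@@H]1[C@H](/C=C(\C)CCB2C3CCCC2CCC3)OC(=O)C1=C | intermediate
26 | (1S,2S,3E,7Z,11S,12Z)-11-[(tert-butyldimethylsilyl)oxy]cembra-3,7,12,15(17)-tetraen-16,2-olide | C=C1C(=O)O[C@H]2/C=C(\C)CC/C=C(C)\CC[C@H](O[Si](C)(C)C(C)(C)C)/C(C)=C\C[C@@H]12 | intermediate
27 | (1S,2S,3E,7Z,11S,12Z)-11-hydroxycembra-3,7,12,15(17)-tetraen-16,2-olide | C=C1C(=O)O[C@H]2/C=C(\C)CC/C=C(C)\CC[C@H](O)/C(C)=C\C[C@@H]12 | intermediate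
28 | (1S,2S,3E,7Z,11S,12Z)-11-(methanesulfonyloxy)cembra-3,7,12,15(17)-tetraen-16,2-olide | C=C1C(=O)O[C@H]2/C=C(\C)CC/C=C(C)\CC[C@H](OS(C)(=O)=O)/C(C)=C\C[C@@H]12 | intermediate
29 | (1S,2S,3E,7Z,11R,12Z)-11-chlorocembra-3,7,12,15(17)-tetraen-16,2-olide | C=C1C(=O)O[C@H]2/C=C(\C)CC/C=C(C)\CC[C@@H](Cl)/C(C)=C\C[C@@H]12 | intermediate
30 | (1S,2S,3E,7S,8R,11R,12Z)-11-chloro-7,8-epoxycembra-3,12,15(17)-trien-16,2-olide | C=C1C(=O)O[C@H]2/C=C(\C)CC[C@@H]3O[C@]3(C)CC[C@@H](Cl)/C(C)=C\C[C@@H]12 | intermediate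
31 | (1S,2S,3E,7S,8S,11R,12Z)-11-chloro-8-hydroperoxy-7-hydroxycembra-3,12,15(17)-trien-16,2-olide | C=C1C(=O)O[C@H]2/C=C(\C)CC[C@H](O)[C@](OO)(C)CC[C@@H](Cl)/C(C)=C\C[C@@H]12 | intermediate
32 | (1S,2S,3E,7S,8S,11S,12Z)-8,11-epidioxy-7-hydroxycembra-3,12,15(17)-trien-16,2-olide | C=C1C(=O)O[C@H]2/C=C(\C)CC[C@H](O)[C@]3(C)CC[C@H](OO3)/C(C)=C\C[C@@H]12 | intermediate
33 | (1S,2S,3E,7S,8S,11S,12Z)-7-acetoxy-8,11-epidioxycembra-3,12,15(17)-trien-16,2-olide (CNP0238885.1) | C=C1C(=O)O[C@H]2/C=C(\C)CC[C@H](OC(C)=O)[C@]3(C)CC[C@H](OO3)/C(C)=C\C[C@@H]12 | target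

Total step count: 22. Longest linear sequence: 18 steps (steps 5 to 22, from 8).

Steps most likely to fail

Step 16. What may go wrong is competing hydroboration of the α-methylene lactone, Heck-type capture of the alkenylpalladium by the enoate, or oligomerization. The fallback masks the enoate before the ring closure and sets out from 24. Conjugate addition of dimethylamine (Me2NH, EtOH, 0 °C) should give the dimethylamine adduct F1. Hydroboration with 9-BBN then gives the B-alkylborane F2 (not isolated), and the same palladium coupling under high dilution should close the ring to the macrocyclic amine F3. Quaternization with MeI gives the trimethylammonium iodide F4, which on treatment with aqueous NaHCO3 loses trimethylamine and comes back to the route at 26.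

Step 15. What may go wrong is poor facial selectivity or erosion of the syn preference in the chromium-mediated addition. The fallback replaces the allylchromium by a configurationally fixed allylboronate and sets out from 21. Acetylation (Ac2O, pyridine) gives the allylic acetate F5, and copper-catalysed SN2′ borylation (B2pin2, CuCl, KOt-Bu, THF, 0 °C) should give the allylboronate F6, whose chain is cis to the CH2B carbon. A BINOL-derived chiral phosphoric acid then catalyses a closed-chair allylboration of dienal 7, which should give the same syn adduct 23 and, after lactonization, comes back to the route at 24.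

Step 20. What may go wrong is acid-promoted transannular participation of the C3=C4 or C12=C13 olefin, or loss of stereospecific opening at the tertiary carbon. The fallback introduces the peroxide oxygen at C11 first and sets out from 30. Displacement of the allylic chloride by hydroperoxide anion (H2O2, CsOH·H2O, DMF, 0 °C) with inversion should give the (11S)-hydroperoxy epoxide F7. A catalytic amount of camphorsulfonic acid in CH2Cl2 then triggers 6-exo opening of the epoxide at C8 with inversion, which comes back to the route at 32 and bypasses steps 20 and 21.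

Further compounds
F1 | step 16 | dimethylamine adduct of 24 (C15 is CH and C17 is CH2NMe2; both C15 epimers) | I/C=C(C)\CC[C@H](O[Si](C)(C)C(C)(C)C)/C(C)=C\C[C@@H]1[C@H](/C=C(\C)C=C)OC(=O)C1CN(C)C
F2 | step 16 | B-alkyl-9-BBN adduct of F1 at C6 | I/C=C(C)\CC[C@H](O[Si](C)(C)C(C)(C)C)/C(C)=C\C[C@@H]1[C@H](/C=C(\C)CCB2C3CCCC2CCC3)OC(=O)C1CN(C)C
F3 | step 16 | macrocyclic amine (26 in which C15 is CH and C17 is CH2NMe2) | CN(C)CC1C(=O)O[C@H]2/C=C(\C)CC/C=C(C)\CC[C@H](O[Si](C)(C)C(C)(C)C)/C(C)=C\C[C@@H]12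
F4 | step 16 | trimethylammonium iodide of F3 | C[N+](C)(C)CC1C(=O)O[C@H]2/C=C(\C)CC/C=C(C)\CC[C@H](O[Si](C)(C)C(C)(C)C)/C(C)=C\C[C@@H]12.[I-]
F5 | step 15 | methyl (5Z,7S,10Z)-3-acetoxy-7-[(tert-butyldimethylsilyl)oxy]-11-iodo-6,10-dimethyl-2-methylideneundeca-5,10-dienoate (C3 epimers) | I/C=C(C)\CC[C@H](O[Si](C)(C)C(C)(C)C)/C(C)=C\CC(OC(C)=O)C(=C)C(=O)OC
F6 | step 15 | methyl (2E,5Z,7S,10Z)-7-[(tert-butyldimethylsilyl)oxy]-11-iodo-6,10-dimethyl-2-[(4,4,5,5-tetramethyl-1,3,2-dioxaborolan-2-yl)methyl]undeca-2,5,10-trienoate | I/C=C(C)\CC[C@H](O[Si](C)(C)C(C)(C)C)/C(C)=C\C/C=C(\CB1OC(C)(C)C(C)(C)O1)C(=O)OC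
F7 | step 20 | (1S,2S,3E,7S,8R,11S,12Z)-7,8-epoxy-11-hydroperoxycembra-3,12,15(17)-trien-16,2-olide | C=C1C(=O)O[C@H]2/C=C(\C)CC[C@@H]3O[C@]3(C)CC[C@H](OO)/C(C)=C\C[C@@H]12
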